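**Plan**

- Retrosynthesis: the ring B quinone is taken back to a 2′,3′,4′,6′-tetramethoxyphenyl ring (C3′/C6′ methyl ethers), and ring C is opened at O1–C2 to an open 1,3-diketone.
- The diketone is cut on both sides of the C4 carbonyl, at C4a–C4 and C4–C3, into a ring A aryl iodide, carbon monoxide and a ring B methoxymethyl ketone; the ketone is cut at C1′–C2 into tetramethoxybenzene and a methoxyacetyl unit.
- Enabling feature: C4 sits between C4a of ring A and the methoxy-bearing C3, and ring A carries equivalent oxygens on both carbons next to C4a (C5 and C8a), so a symmetric iodide serves and either freed phenol closes ring C to the same 5-hydroxy-7-methoxy pattern.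
- Forward: ring A iodide (steps 1–2) and ring B ketone (step 3) are joined through CO (step 4); acid closes ring C (step 5); ring B is oxidised to the quinone last (step 6).
- Stereochemistry: the target is achiral; the only stereocentre on the route, C3 of the open diketone, is racemic and enolisable and vanishes when ring C aromatises.

Key step: step 4

Remark: the quinone oxygens introduced in step 6 are taken to come from water (aryl–oxygen cleavage with loss of methanol), and the enolate of step 4 is drawn as the sodium-chelated Z isomer, whose geometry has no bearing on the product.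

**Route**

Step 1
Reactants: 1 5-methoxyresorcinol
Product: 2 1-methoxy-3,5-bis(methoxymethoxy)benzene
Conditions: NaH (2.4 equiv), MOMCl (2.3 equiv), DMF, 0 °C to rt
Reagents that add atoms: chloromethyl methyl ether, COCCl
Why: Williamson ether synthesis in which both phenoxides are O-alkylated by the reactive α-chloro ether, giving acetals that withstand the organolithium and enolate steps and fall off under the acid used later for ring closure.

Step 2
Reactants: 2 1-methoxy-3,5-bis(methoxymethoxy)benzene
Product: 4 2-iodo-5-methoxy-1,3-bis(methoxymethoxy)benzene, via aryllithium 3 (not isolated)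
Conditions: n-BuLi (1.1 equiv), THF, 0 °C; then I2, −78 °C to rt
Reagents that add atoms: iodine, II
Why: Directed ortho-metalation should remove the ring hydrogen flanked by the two chelating OMOM groups (stronger directors than OMe, acting together at that carbon), and iodinolysis of aryllithium 3 fixes the halogen there, any isomer metalated between OMe and OMOM being separated at this stage.

Step 3
Reactants: 5 1,2,3,5-tetramethoxybenzene; 6 methoxyacetyl chloride
Product: 7 2-methoxy-1-(2,3,4,6-tetramethoxyphenyl)ethanone
Conditions: SnCl4 (1.1 equiv), CH2Cl2, −20 to 0 °C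
Reagents that add atoms: none
Why: Friedel–Crafts acylation at one of the two equivalent free positions of 5, each ortho to two and para to one methoxy group, so only one ketone can form, with the mild Lewis acid SnCl4 at low temperature chosen to limit ortho O-demethylation.

Step 4
Reactants: 4 2-iodo-5-methoxy-1,3-bis(methoxymethoxy)benzene; 8 carbon monoxide; 7 2-methoxy-1-(2,3,4,6-tetramethoxyphenyl)ethanone
Product: 10 2-methoxy-1-[4-methoxy-2,6-bis(methoxymethoxy)phenyl]-3-(2,3,4,6-tetramethoxyphenyl)propane-1,3-dione, via sodium enolate 9 (not isolated)
Conditions: 7 (2 equiv), NaN(SiMe3)2 (2 equiv), THF, 0 °C; then 4 (1 equiv), Pd(dba)2 (5 mol %), Xantphos (5 mol %), CO (1 atm), 70 °C; aq NH4Cl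
Reagents that add atoms: none
Why: Oxidative addition of iodide 4 to the zerovalent palladium–Xantphos complex, migratory insertion of CO to give the aroylpalladium iodide, exchange of iodide for enolate 9 and carbon–carbon reductive elimination create the C4a–C4 and C4–C3 bonds in one operation and return zerovalent palladium. The closest known reaction is the palladium-catalysed carbonylative α-arylation of aryl alkyl ketones with aryl iodides to 1,3-diketones, here applied to an α-methoxy ketone. No ring is closed, and the single new stereocentre (the methoxy-bearing C3) arises racemic and enolisable and disappears when ring C becomes aromatic in step 5, so it needs no control. The selectivity required is carbonylative over direct α-arylation and C- over O-acylation: the two ortho acetal groups of 4 retard direct aryl–enolate reductive elimination so that CO insertion wins under a CO atmosphere, and the wide bite angle of the ligand accelerates acyl–carbon reductive elimination. The second equivalent of 9 deprotonates the more acidic product, which is held as its chelated sodium diketonate; this drives the reaction forward, shields the product from a second acylation and lets any O-acylated enol ester be converted to the diketone by acyl transfer, while the liberated ketone 7 is recovered. Both ortho positions of 4 being substituted rules out aryne formation under the basic conditions, and the methoxy group of 7 leaves only one enolisable carbon.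

Step 5
Reactants: 10 2-methoxy-1-[4-methoxy-2,6-bis(methoxymethoxy)phenyl]-3-(2,3,4,6-tetramethoxyphenyl)propane-1,3-dione
Product: 12 5-hydroxy-3,7-dimethoxy-2-(2,3,4,6-tetramethoxyphenyl)-4H-chromen-4-one, via bis-phenol diketone 11 (not isolated)
Conditions: conc. HCl (10 equiv), MeOH, 60 °C
Reagents that add atoms: none
Why: Acid-catalysed acetal methanolysis frees both phenols, either of the two equivalent hydroxyl groups adds to the ring B carbonyl (6-exo-trig, cyclic hemiketal) and loss of water gives the aromatic 4-pyranone, the classical cyclodehydration of o-hydroxyaryl 1,3-diketones to flavones, the other hydroxyl ending as the chelated 5-OH.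

Step 6
Reactants: 12 5-hydroxy-3,7-dimethoxy-2-(2,3,4,6-tetramethoxyphenyl)-4H-chromen-4-one
Product: 13 2-(5-hydroxy-3,7-dimethoxy-4-oxo-4H-chromen-2-yl)-3,5-dimethoxycyclohexa-2,5-diene-1,4-dione
Conditions: (NH4)2Ce(NO3)6 (2.5 equiv), aq MeCN, 0 °C
Reagents that add atoms: water, O
Why: Oxidative demethylation of a para-dimethoxyarene by tetravalent cerium should act on ring B, the only electron-rich ring with a para pair of methoxy groups (C3′/C6′), giving the 1,4-benzoquinone with the C2′ and C4′ methoxy groups retained, whereas ring A is deactivated by the chromone carbonyl and its hydroxyl is tied up in the hydrogen bond to the C4 carbonyl.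

**Compound list**

1 | 5-methoxyresorcinol (5-methoxybenzene-1,3-diol) | COc1cc(O)cc(O)c1 | starting material
2 | 1-methoxy-3,5-bis(methoxymethoxy)benzene | COCOc1cc(OC)cc(OCOC)c1 | intermediate
3 | 4-methoxy-2,6-bis(methoxymethoxy)phenyllithium (not isolated) | [Li]c1c(OCOC)cc(OC)cc1OCOC | intermediate
4 | 2-iodo-5-methoxy-1,3-bis(methoxymethoxy)benzene | COCOc1cc(OC)cc(OCOC)c1I | intermediate
5 | 1,2,3,5-tetramethoxybenzene | COc1cc(OC)c(OC)c(OC)c1 | starting material
6 | methoxyacetyl chloride | COCC(=O)Cl | starting material
7 | 2-methoxy-1-(2,3,4,6-tetramethoxyphenyl)ethanone | COCC(=O)c1c(OC)cc(OC)c(OC)c1OC | intermediate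
8 | carbon monoxide | [C-]#[O+] | starting material
9 | sodium (Z)-2-methoxy-1-(2,3,4,6-tetramethoxyphenyl)ethen-1-olate (not isolated) | [Na+].[O-]/C(=C\OC)c1c(OC)cc(OC)c(OC)c1OC | intermediate
10 | 2-methoxy-1-[4-methoxy-2,6-bis(methoxymethoxy)phenyl]-3-(2,3,4,6-tetramethoxyphenyl)propane-1,3-dione (racemic, enolisable) | COCOc1cc(OC)cc(OCOC)c1C(=O)C(OC)C(=O)c1c(OC)cc(OC)c(OC)c1OC | intermediate
11 | 1-(2,6-dihydroxy-4-methoxyphenyl)-2-methoxy-3-(2,3,4,6-tetramethoxyphenyl)propane-1,3-dione (racemic, not isolated) | COc1cc(O)c(C(=O)C(OC)C(=O)c2c(OC)cc(OC)c(OC)c2OC)c(O)c1 | intermediate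
12 | 5-hydroxy-3,7-dimethoxy-2-(2,3,4,6-tetramethoxyphenyl)-4H-chromen-4-one | COc1cc(O)c2c(c1)oc(-c1c(OC)cc(OC)c(OC)c1OC)c(OC)c2=O | intermediate
13 | 2-(5-hydroxy-3,7-dimethoxy-4-oxo-4H-chromen-2-yl)-3,5-dimethoxycyclohexa-2,5-diene-1,4-dione | COC1=CC(=O)C(c2oc3cc(OC)cc(O)c3c(=O)c2OC)=C(OC)C1=O | target

**Step count**

Total steps: 6. Longest linear sequence: 5 steps (steps 1, 2, 4, 5, 6, from compound 1).

**Steps most likely to fail**

1. Step 4. Oxidative addition and CO insertion at the doubly ortho-substituted iodide may be slow, so that reductive deiodination or direct α-arylation competes; the hindered enolate may also acylate on oxygen or fail to couple. Fallback, from 2 back to 10, making the same two bonds without palladium: compound 2 is lithiated as in step 2 and aryllithium 3 is quenched with N,N-dimethylformamide to give 4-methoxy-2,6-bis(methoxymethoxy)benzaldehyde F1. Addition of F1 at −78 °C to enolate 9 (prepared from 7 and NaN(SiMe3)2 as in step 4) and a cold aqueous quench should give the aldol 3-hydroxy-2-methoxy-3-[4-methoxy-2,6-bis(methoxymethoxy)phenyl]-1-(2,3,4,6-tetramethoxyphenyl)propan-1-one F2 as a mixture of racemic diastereomers. Oxidation of the secondary alcohol with Dess–Martin periodinane (NaHCO3, CH2Cl2) should converge both diastereomers on diketone 10, where the route is rejoined.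

2. Step 6. One-electron oxidation of the ring A phenol (oxidative coupling or over-oxidation) may compete with the oxidation of ring B. Fallback, from 12 back to 13, with ring A masked: the chelated hydroxyl of 12 is alkylated (NaH, MOMCl, DMF) to 3,7-dimethoxy-5-(methoxymethoxy)-2-(2,3,4,6-tetramethoxyphenyl)-4H-chromen-4-one F3, in which ring A is a plain resorcinol diether on a carbonyl-bearing ring. Oxidation with (NH4)2Ce(NO3)6 in aqueous MeCN should then give 2-[3,7-dimethoxy-5-(methoxymethoxy)-4-oxo-4H-chromen-2-yl]-3,5-dimethoxycyclohexa-2,5-diene-1,4-dione F4. Brief treatment with CF3CO2H in wet CH2Cl2, which the quinone tolerates far better than base, should release 13.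

3. Step 3. The Lewis acid may cleave the methyl ether ortho to the new carbonyl by chelation, and the methoxyacetyl cation may lose CO and then alkylate instead of acylate the arene. Fallback, from 5 back to 7, with no Lewis acid and no acylium ion: n-BuLi in THF (0 °C to rt) removes one of the two equivalent hydrogens flanked by two methoxy groups (directed ortho-metalation) to give 2,3,4,6-tetramethoxyphenyllithium F5. This is added at −78 °C to N,2-dimethoxy-N-methylacetamide; the chelated tetrahedral adduct should collapse on aqueous work-up to ketone 7.

Further compounds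
F1 | step 4 | 4-methoxy-2,6-bis(methoxymethoxy)benzaldehyde | COCOc1cc(OC)cc(OCOC)c1C=O
F2 | step 4 | 3-hydroxy-2-methoxy-3-[4-methoxy-2,6-bis(methoxymethoxy)phenyl]-1-(2,3,4,6-tetramethoxyphenyl)propan-1-one (mixture of racemic diastereomers) | COCOc1cc(OC)cc(OCOC)c1C(O)C(OC)C(=O)c1c(OC)cc(OC)c(OC)c1OC
F3 | step 6 | 3,7-dimethoxy-5-(methoxymethoxy)-2-(2,3,4,6-tetramethoxyphenyl)-4H-chromen-4-one | COCOc1cc(OC)cc2oc(-c3c(OC)cc(OC)c(OC)c3OC)c(OC)c(=O)c12
F4 | step 6 | 2-[3,7-dimethoxy-5-(methoxymethoxy)-4-oxo-4H-chromen-2-yl]-3,5-dimethoxycyclohexa-2,5-diene-1,4-dione | COCOc1cc(OC)cc2oc(C3=C(OC)C(=O)C(OC)=CC3=O)c(OC)c(=O)c12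
F5 | step 3 | 2,3,4,6-tetramethoxyphenyllithium | [Li]c1c(OC)cc(OC)c(OC)c1OC
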